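Numbering the C15 chain from the alkyne carbon (C1), the target is a 2,8-dioxabicyclo[5.2.1]decane: an oxolane (ring A, O bridging C6 and C9) bridged by an oxocane (ring B, O bridging C7 and C13). In ring B the C10 acetoxy and C12 bromo carbons flank the C11 methylene, a disguised β-hydroxy ketone. The route therefore closes ring B last by a samarium Reformatsky aldol: the enolate of a bromomethyl ketone on C9 adds to an (R)-2-alkoxybutanal tethered through the C7 oxygen of a cis-3,5-disubstituted oxolane. One operation forms C11–C12, ring B and the C12 carbinol, which then directs the C10 reduction and is replaced by bromide with inversion.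

Key step: step 10

Remark: 1, 5 and all reagents are taken as commercially available; 4 and 7 are carried as mixtures of anomers (that centre is erased in step 6); chain atoms C6, C7, C9, C10, C12, C13 are locants 9, 1, 7, 6, 4, 3 in the bicyclic names.

Step 1
Reactants: 1 (±)-hexa-1,5-dien-3-ol
Product: 2 (2R,3S)-1,2-epoxyhex-5-en-3-ol
Conditions: Ti(Oi-Pr)4 (10 mol %), L-(+)-diisopropyl tartrate (12 mol %), t-BuOOH (0.6 equiv), 4 Å molecular sieves, CH2Cl2, −20 °C
Reagents that add atoms: tert-butyl hydroperoxide, CC(C)(C)OO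
Why: Sharpless asymmetric epoxidation run as a kinetic resolution: the L-(+)-tartrate catalyst should epoxidise only the (S)-enantiomer of the secondary allylic alcohol at its vinyl group (the homoallylic alkene is not activated) and erythro-selectively, which sets C6 (S) and C7 (R) and leaves (R)-1 behind.

Step 2
Reactants: 2 (2R,3S)-1,2-epoxyhex-5-en-3-ol
Product: 3 (2R,3S)-1-(1,3-dithian-2-yl)hex-5-ene-2,3-diol
Conditions: 1,3-dithiane (2.5 equiv), n-BuLi, THF, −30 °C; then 2, −30 → 0 °C; H2O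
Reagents that add atoms: 1,3-dithiane, C1CSCSC1
Why: Corey–Seebach umpolung: the excess lithiated dithiane (the first equivalent only deprotonates the hydroxyl) should open the epoxide by SN2 attack at its unsubstituted carbon C8, so C7 is untouched and C9 arrives at the aldehyde oxidation level.

Step 3
Reactants: 3 (2R,3S)-1-(1,3-dithian-2-yl)hex-5-ene-2,3-diol
Product: 4 (2S,3R)-5-methoxy-2-(prop-2-en-1-yl)oxolan-3-ol
Conditions: PhI(O2CCF3)2 (1.5 equiv), MeOH, 0 °C
Reagents that add atoms: methanol, CO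
Why: Oxidative dethioacetalisation with a hypervalent iodine reagent in methanol: the sulfur-activated C9 should be trapped by the C6 hydroxyl (five-membered ring; the C7 hydroxyl could only form an oxetane) and by methanol, giving the methyl furanoside and thereby differentiating the two hydroxyls without a protecting group.

Step 4
Reactants: 5 methyl (2S)-2-hydroxybutanoate
Product: 6 methyl (2S)-2-{[(trifluoromethyl)sulfonyl]oxy}butanoate
Conditions: (CF3SO2)2O, 2,6-lutidine, CH2Cl2, −78 → 0 °C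
Reagents that add atoms: trifluoromethanesulfonic anhydride, O=S(=O)(OS(=O)(=O)C(F)(F)F)C(F)(F)F
Why: O-Sulfonylation of the α-hydroxy ester breaks no bond to the stereocentre, so the (S)-triflate, a configurationally stable SN2 electrophile, should form with retention.

Step 5
Reactants: 4 (2S,3R)-5-methoxy-2-(prop-2-en-1-yl)oxolan-3-ol; 6 methyl (2S)-2-{[(trifluoromethyl)sulfonyl]oxy}butanoate
Product: 7 methyl (2R)-2-{[(2S,3R)-5-methoxy-2-(prop-2-en-1-yl)oxolan-3-yl]oxy}butanoate
Conditions: NaH, THF, 0 °C; then 6, −20 °C → rt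
Reagents that add atoms: none
Why: Williamson ether synthesis: the sodium alkoxide of 4 should displace the α-carbonyl-activated secondary triflate by clean SN2 with inversion, which sets C13 (R); the acetal is inert to base.

Step 6
Reactants: 7 methyl (2R)-2-{[(2S,3R)-5-methoxy-2-(prop-2-en-1-yl)oxolan-3-yl]oxy}butanoate
Product: 9 methyl (2R)-2-{[(2S,3R,5R)-2-(prop-2-en-1-yl)-5-[2-(trimethylsilyl)ethynyl]oxolan-3-yl]oxy}butanoate, via cyclic oxocarbenium ion 8 (not isolated)
Conditions: Bu3SnC≡CSiMe3 (2 equiv), Me3SiOTf (1.2 equiv), CH2Cl2, −78 → −30 °C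
Reagents that add atoms: tributyl[(trimethylsilyl)ethynyl]stannane, CCCC[Sn](CCCC)(CCCC)C#C[Si](C)(C)C
Why: Lewis acid C-glycosylation of the furanosyl oxocarbenium ion 8 with an alkynylstannane: inside attack on the envelope conformer with the C7 alkoxy group pseudoaxial should deliver the alkyne cis to the C7 oxygen and trans to the C6 allyl group, which sets C9 (R); excess stannane at low temperature should outrun Prins capture by the allyl group.

Step 7
Reactants: 9 methyl (2R)-2-{[(2S,3R,5R)-2-(prop-2-en-1-yl)-5-[2-(trimethylsilyl)ethynyl]oxolan-3-yl]oxy}butanoate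
Product: 10 methyl (2R)-2-{[(2S,3R,5R)-5-(2-bromoethynyl)-2-(prop-2-en-1-yl)oxolan-3-yl]oxy}butanoate
Conditions: NBS (1.2 equiv), AgNO3 (10 mol %), acetone, rt, dark
Reagents that add atoms: N-bromosuccinimide, BrN1C(=O)CCC1=O
Why: Silver-catalysed desilylative bromination: AgNO3 converts the trimethylsilyl alkyne into a silver acetylide that NBS brominates, giving the 1-bromoalkyne without touching the terminal alkene or the ester.

Step 8
Reactants: 10 methyl (2R)-2-{[(2S,3R,5R)-5-(2-bromoethynyl)-2-(prop-2-en-1-yl)oxolan-3-yl]oxy}butanoate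
Product: 11 (2R)-2-{[(2S,3R,5R)-5-(2-bromoethynyl)-2-(prop-2-en-1-yl)oxolan-3-yl]oxy}butanal
Conditions: i-Bu2AlH (1.1 equiv), CH2Cl2, −78 °C; aq. KNaC4H4O6 (potassium sodium tartrate)
Reagents that add atoms: none
Why: Partial reduction of an α-alkoxy ester with i-Bu2AlH at −78 °C: the chelated tetrahedral aluminate should survive until work-up, so the aldehyde forms without over-reduction, without epimerisation at C13 and without hydroalumination of the bromoalkyne.

Step 9
Reactants: 11 (2R)-2-{[(2S,3R,5R)-5-(2-bromoethynyl)-2-(prop-2-en-1-yl)oxolan-3-yl]oxy}butanal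
Product: 12 (2R)-2-{[(2S,3R,5R)-5-(2-bromoacetyl)-2-(prop-2-en-1-yl)oxolan-3-yl]oxy}butanal
Conditions: (XPhos)AuNTf2 (2 mol %), H2O (3 equiv), ClCH2CH2Cl, rt
Reagents that add atoms: water, O
Why: Gold-catalysed hydration of a 1-haloalkyne: water should add to the alkyne carbon remote from bromine, giving the bromomethyl ketone regioselectively under neutral conditions that the aldehyde, the alkene and both stereocentres α to oxygen tolerate.

Step 10
Reactants: 12 (2R)-2-{[(2S,3R,5R)-5-(2-bromoacetyl)-2-(prop-2-en-1-yl)oxolan-3-yl]oxy}butanal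
Product: 14 (1R,3R,4R,7R,9S)-3-ethyl-4-hydroxy-9-(prop-2-en-1-yl)-2,8-dioxabicyclo[5.2.1]decan-6-one, via trivalent samarium enolate 13 (not isolated)
Conditions: SmI2 (2.2 equiv), THF, −78 °C, slow addition of 12 (final 0.005 M); aq. NH4Cl
Reagents that add atoms: none
Why: SmI2 reduces the C–Br bond of 12 by two single-electron transfers to the trivalent samarium enolate 13, whose carbon terminus C11 adds to the tethered aldehyde carbon C12 through a samarium-bridged, chair-like aldol transition state. The closest known reaction type is the SmI2-mediated intramolecular Reformatsky (aldol) cyclisation of α-bromo ketones onto aldehydes, an established entry to eight- and nine-membered rings. Ring B (the oxocane) is closed in the 8-(enolendo)-exo-trig mode, and because both arms sit cis on ring A the bridged 2,8-dioxabicyclo[5.2.1]decane forms at the same time. The new stereocentre C12 is controlled by C13: samarium chelates the aldehyde oxygen and the α-ether oxygen, the ring constraint keeps that C–O bond gauche to the forming bond, and C11 should approach past the C13 hydrogen and not the ethyl group, giving the 12,13-syn (12R) carbinol, on purpose epimeric to the final bromide. The step needs chemoselectivity (C–Br reduction before ketyl formation at the aldehyde, secured by the much faster reduction of α-bromo ketones at −78 °C without additives) and cyclisation over oligomerisation (secured by slow addition at high dilution and by the cis template). The C9–O bond α to the ketone should survive because only about two equivalents of reductant are present.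

Step 11
Reactants: 14 (1R,3R,4R,7R,9S)-3-ethyl-4-hydroxy-9-(prop-2-en-1-yl)-2,8-dioxabicyclo[5.2.1]decan-6-one
Product: 15 (1R,3R,4R,6R,7R,9S)-3-ethyl-6-hydroxy-9-(prop-2-en-1-yl)-2,8-dioxabicyclo[5.2.1]decan-4-yl 4-nitrobenzoate
Conditions: 4-O2NC6H4CHO (4 equiv), SmI2 (30 mol %, premixed with the aldehyde), THF, −10 °C
Reagents that add atoms: 4-nitrobenzaldehyde, O=Cc1ccc(cc1)[N+](=O)[O-]
Why: Evans–Tishchenko reduction: the aldehyde adds to the C12 hydroxyl on samarium and its formyl hydrogen should be transferred to the C10 carbonyl through a six-membered chair transition state, which sets C10 (R) 1,3-anti to C12 and at the same time leaves the C12 oxygen masked as a 4-nitrobenzoate.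

Step 12
Reactants: 15 (1R,3R,4R,6R,7R,9S)-3-ethyl-6-hydroxy-9-(prop-2-en-1-yl)-2,8-dioxabicyclo[5.2.1]decan-4-yl 4-nitrobenzoate
Product: 16 (1R,3R,4R,6R,7R,9S)-6-(acetyloxy)-3-ethyl-9-(prop-2-en-1-yl)-2,8-dioxabicyclo[5.2.1]decan-4-yl 4-nitrobenzoate
Conditions: Ac2O, pyridine, DMAP (cat.), CH2Cl2, rt
Reagents that add atoms: acetic anhydride, CC(=O)OC(C)=O
Why: DMAP-catalysed acylation of the free secondary C10 hydroxyl installs the acetate of the target with retention.

Step 13
Reactants: 16 (1R,3R,4R,6R,7R,9S)-6-(acetyloxy)-3-ethyl-9-(prop-2-en-1-yl)-2,8-dioxabicyclo[5.2.1]decan-4-yl 4-nitrobenzoate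
Product: 17 (1R,3R,4R,6R,7R,9S)-3-ethyl-4-hydroxy-9-(prop-2-en-1-yl)-2,8-dioxabicyclo[5.2.1]decan-6-yl acetate
Conditions: NaN3, MeOH, 40 °C
Reagents that add atoms: none
Why: Azide-promoted methanolysis (transesterification): the electron-poor 4-nitrobenzoate should be cleaved much faster than the alkyl acetate, releasing the C12 hydroxyl, while acyl migration is avoided at near-neutral pH.

Step 14
Reactants: 17 (1R,3R,4R,6R,7R,9S)-3-ethyl-4-hydroxy-9-(prop-2-en-1-yl)-2,8-dioxabicyclo[5.2.1]decan-6-yl acetate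
Product: 18 (1R,3R,4S,6R,7R,9S)-4-bromo-3-ethyl-9-(prop-2-en-1-yl)-2,8-dioxabicyclo[5.2.1]decan-6-yl acetate
Conditions: CBr4, P(n-C8H17)3, toluene, 70 °C
Reagents that add atoms: carbon tetrabromide, BrC(Br)(Br)Br
Why: Appel-type bromination with trioctylphosphine and CBr4: the alkoxyphosphonium ion should be displaced by bromide in an SN2 reaction with inversion, converting the (12R)-alcohol into the (12S)-bromide of the target.

Step 15
Reactants: 18 (1R,3R,4S,6R,7R,9S)-4-bromo-3-ethyl-9-(prop-2-en-1-yl)-2,8-dioxabicyclo[5.2.1]decan-6-yl acetate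
Product: 19 (1R,3R,4S,6R,7R,9S)-4-bromo-3-ethyl-9-[(2E)-4-oxobut-2-en-1-yl]-2,8-dioxabicyclo[5.2.1]decan-6-yl acetate
Conditions: (E)-crotonaldehyde (5 equiv), second-generation Hoveyda–Grubbs catalyst RuCl2(H2IMes)(=CH-C6H4-2-Oi-Pr) (5 mol %), CH2Cl2, 40 °C
Reagents that add atoms: (E)-crotonaldehyde, C/C=C/C=O
Why: Olefin cross-metathesis of the terminal alkene with excess crotonaldehyde: the electron-poor partner does not homodimerise readily and the conjugated product should form under thermodynamic control as the E isomer.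

Step 16
Reactants: 19 (1R,3R,4S,6R,7R,9S)-4-bromo-3-ethyl-9-[(2E)-4-oxobut-2-en-1-yl]-2,8-dioxabicyclo[5.2.1]decan-6-yl acetate
Product: 20 (1R,3R,4S,6R,7R,9S)-4-bromo-3-ethyl-9-[(2E)-pent-2-en-4-yn-1-yl]-2,8-dioxabicyclo[5.2.1]decan-6-yl acetate
Conditions: Me3SiCHN2, LiN(i-Pr)2, THF, −78 °C; then 19, −78 → 0 °C
Reagents that add atoms: (trimethylsilyl)diazomethane, C[Si](C)(C)C=[N+]=[N-]
Why: Colvin rearrangement: lithiated trimethylsilyldiazomethane adds to the aldehyde and, after loss of silanolate and dinitrogen with a 1,2-hydrogen shift, should give the terminal alkyne with the E alkene intact, at a temperature at which the acetate and the secondary bromide are not attacked.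

Compound list
1 | (±)-hexa-1,5-dien-3-ol | C=CCC(O)C=C | starting material
2 | (2R,3S)-1,2-epoxyhex-5-en-3-ol, that is (1S)-1-[(2R)-oxiran-2-yl]but-3-en-1-ol | C=CC[C@H](O)[C@H]1CO1 | intermediate
3 | (2R,3S)-1-(1,3-dithian-2-yl)hex-5-ene-2,3-diol | C=CC[C@H](O)[C@H](O)CC1SCCCS1 | intermediate
4 | (2S,3R)-5-methoxy-2-(prop-2-en-1-yl)oxolan-3-ol (both anomers) | C=CC[C@@H]1OC(OC)C[C@H]1O | intermediate
5 | methyl (2S)-2-hydroxybutanoate | CC[C@H](O)C(=O)OC | starting material
6 | methyl (2S)-2-{[(trifluoromethyl)sulfonyl]oxy}butanoate | CC[C@H](OS(=O)(=O)C(F)(F)F)C(=O)OC | intermediate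
7 | methyl (2R)-2-{[(2S,3R)-5-methoxy-2-(prop-2-en-1-yl)oxolan-3-yl]oxy}butanoate (both anomers) | C=CC[C@@H]1OC(OC)C[C@H]1O[C@H](CC)C(=O)OC | intermediate
8 | (2S,3R)-3-{[(2R)-1-methoxy-1-oxobutan-2-yl]oxy}-2-(prop-2-en-1-yl)-3,4-dihydro-2H-furan-1-ium (cyclic oxocarbenium ion) | C=CC[C@@H]1[O+]=CC[C@H]1O[C@H](CC)C(=O)OC | intermediate (not isolated)
9 | methyl (2R)-2-{[(2S,3R,5R)-2-(prop-2-en-1-yl)-5-[2-(trimethylsilyl)ethynyl]oxolan-3-yl]oxy}butanoate | C=CC[C@@H]1O[C@@H](C#C[Si](C)(C)C)C[C@H]1O[C@H](CC)C(=O)OC | intermediate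
10 | methyl (2R)-2-{[(2S,3R,5R)-5-(2-bromoethynyl)-2-(prop-2-en-1-yl)oxolan-3-yl]oxy}butanoate | C=CC[C@@H]1O[C@@H](C#CBr)C[C@H]1O[C@H](CC)C(=O)OC | intermediate
11 | (2R)-2-{[(2S,3R,5R)-5-(2-bromoethynyl)-2-(prop-2-en-1-yl)oxolan-3-yl]oxy}butanal | C=CC[C@@H]1O[C@@H](C#CBr)C[C@H]1O[C@H](CC)C=O | intermediate
12 | (2R)-2-{[(2S,3R,5R)-5-(2-bromoacetyl)-2-(prop-2-en-1-yl)oxolan-3-yl]oxy}butanal | C=CC[C@@H]1O[C@@H](C(=O)CBr)C[C@H]1O[C@H](CC)C=O | intermediate
13 | diiodo({1-[(2R,4R,5S)-4-{[(2R)-1-oxobutan-2-yl]oxy}-5-(prop-2-en-1-yl)oxolan-2-yl]ethenyl}oxy)samarium (trivalent samarium enolate of 12) | C=CC[C@@H]1O[C@@H](C(=C)O[Sm](I)I)C[C@H]1O[C@H](CC)C=O | intermediate (not isolated)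
14 | (1R,3R,4R,7R,9S)-3-ethyl-4-hydroxy-9-(prop-2-en-1-yl)-2,8-dioxabicyclo[5.2.1]decan-6-one | C=CC[C@@H]1O[C@@H]2C[C@H]1O[C@H](CC)[C@H](O)CC2=O | intermediate
15 | (1R,3R,4R,6R,7R,9S)-3-ethyl-6-hydroxy-9-(prop-2-en-1-yl)-2,8-dioxabicyclo[5.2.1]decan-4-yl 4-nitrobenzoate | C=CC[C@@H]1O[C@@H]2C[C@H]1O[C@H](CC)[C@H](OC(=O)c3ccc(cc3)[N+](=O)[O-])C[C@H]2O | intermediate
16 | (1R,3R,4R,6R,7R,9S)-6-(acetyloxy)-3-ethyl-9-(prop-2-en-1-yl)-2,8-dioxabicyclo[5.2.1]decan-4-yl 4-nitrobenzoate | C=CC[C@@H]1O[C@@H]2C[C@H]1O[C@H](CC)[C@H](OC(=O)c3ccc(cc3)[N+](=O)[O-])C[C@H]2OC(C)=O | intermediate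
17 | (1R,3R,4R,6R,7R,9S)-3-ethyl-4-hydroxy-9-(prop-2-en-1-yl)-2,8-dioxabicyclo[5.2.1]decan-6-yl acetate | C=CC[C@@H]1O[C@@H]2C[C@H]1O[C@H](CC)[C@H](O)C[C@H]2OC(C)=O | intermediate
18 | (1R,3R,4S,6R,7R,9S)-4-bromo-3-ethyl-9-(prop-2-en-1-yl)-2,8-dioxabicyclo[5.2.1]decan-6-yl acetate | C=CC[C@@H]1O[C@@H]2C[C@H]1O[C@H](CC)[C@@H](Br)C[C@H]2OC(C)=O | intermediate
19 | (1R,3R,4S,6R,7R,9S)-4-bromo-3-ethyl-9-[(2E)-4-oxobut-2-en-1-yl]-2,8-dioxabicyclo[5.2.1]decan-6-yl acetate | O=C/C=C/C[C@@H]1O[C@@H]2C[C@H]1O[C@H](CC)[C@@H](Br)C[C@H]2OC(C)=O | intermediate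
20 | (1R,3R,4S,6R,7R,9S)-4-bromo-3-ethyl-9-[(2E)-pent-2-en-4-yn-1-yl]-2,8-dioxabicyclo[5.2.1]decan-6-yl acetate | C#C/C=C/C[C@@H]1O[C@@H]2C[C@H]1O[C@H](CC)[C@@H](Br)C[C@H]2OC(C)=O | target

Total step count: 16. Longest linear sequence: 15 steps (1 to 20 through steps 1–3 and 5–16; step 4 is a one-step branch).

Steps most likely to fail

Step 10. What may go wrong is poor facial selectivity at the aldehyde during the medium-ring aldol closure, so that the C12 epimer forms beside 14. The fallback sets out from 12 and comes back at 14. The samarium closure is run as described, and the mixture of 14 and its C12 epimer, (1R,3R,4S,7R,9S)-3-ethyl-4-hydroxy-9-(prop-2-en-1-yl)-2,8-dioxabicyclo[5.2.1]decan-6-one F1, is dehydrated (MsCl, Et3N, CH2Cl2, 0 °C → rt) to the ring enone (1R,3R,4Z,7R,9S)-3-ethyl-9-(prop-2-en-1-yl)-2,8-dioxabicyclo[5.2.1]dec-4-en-6-one F2. Copper-catalysed conjugate borylation (B2pin2, CuCl, NaOt-Bu, a chiral bisphosphine chosen to match the substrate, MeOH, THF) would then set C12 under catalyst control and give the β-boryl ketone (1R,3R,4R,7R,9S)-3-ethyl-9-(prop-2-en-1-yl)-4-(4,4,5,5-tetramethyl-1,3,2-dioxaborolan-2-yl)-2,8-dioxabicyclo[5.2.1]decan-6-one F3. Oxidation with NaBO3 (retention) would return 14, so C12 is then fixed by the borylation and not by the aldol.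

Step 6. What may go wrong is capture of the oxocarbenium ion by the pendant allyl group (Prins cyclisation) or loss of anomeric selectivity under strongly ionising Lewis acid conditions. The fallback sets out from 7 and comes back at 9. The anomeric methoxy group is exchanged for a sulfone (PhSO2H, CaCl2, CH2Cl2) to give methyl (2R)-2-{[(2S,3R)-5-(benzenesulfonyl)-2-(prop-2-en-1-yl)oxolan-3-yl]oxy}butanoate F4. Treatment of this with [(trimethylsilyl)ethynyl]zinc bromide (from the lithium acetylide and ZnBr2, THF, 0 °C → rt) should replace the sulfinate within a tight ion pair, without free Lewis acid, and with the same inside-attack preference.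

Step 14. What may go wrong is that the SN2 displacement at the hindered C12 is overtaken by elimination, or by participation of the 1,3-related C10 acetate (dioxanylium formation), which would erode the inversion. The fallback sets out from 15 and comes back at 18; it brings bromide in before the acetate. Silylation of 15 (Et3SiOTf, 2,6-lutidine) gives (1R,3R,4R,6R,7R,9S)-3-ethyl-9-(prop-2-en-1-yl)-6-[(triethylsilyl)oxy]-2,8-dioxabicyclo[5.2.1]decan-4-yl 4-nitrobenzoate F5. Methanolysis (K2CO3, MeOH) gives (1R,3R,4R,6R,7R,9S)-3-ethyl-9-(prop-2-en-1-yl)-6-[(triethylsilyl)oxy]-2,8-dioxabicyclo[5.2.1]decan-4-ol F6. Bromination (CBr4, P(n-C8H17)3, toluene, 70 °C) now has a non-participating neighbour and gives triethyl{[(1R,3R,4S,6R,7R,9S)-4-bromo-3-ethyl-9-(prop-2-en-1-yl)-2,8-dioxabicyclo[5.2.1]decan-6-yl]oxy}silane F7. Desilylation (HF·pyridine, THF) gives (1R,3R,4S,6R,7R,9S)-4-bromo-3-ethyl-9-(prop-2-en-1-yl)-2,8-dioxabicyclo[5.2.1]decan-6-ol F8, and acetylation (Ac2O, pyridine, DMAP) returns 18.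

Further compounds
F1 | step 10 | (1R,3R,4S,7R,9S)-3-ethyl-4-hydroxy-9-(prop-2-en-1-yl)-2,8-dioxabicyclo[5.2.1]decan-6-one | C=CC[C@@H]1O[C@@H]2C[C@H]1O[C@H](CC)[C@@H](O)CC2=O
F2 | step 10 | (1R,3R,4Z,7R,9S)-3-ethyl-9-(prop-2-en-1-yl)-2,8-dioxabicyclo[5.2.1]dec-4-en-6-one | C=CC[C@@H]1O[C@@H]2C[C@H]1O[C@H](CC)/C=C\C2=O
F3 | step 10 | (1R,3R,4R,7R,9S)-3-ethyl-9-(prop-2-en-1-yl)-4-(4,4,5,5-tetramethyl-1,3,2-dioxaborolan-2-yl)-2,8-dioxabicyclo[5.2.1]decan-6-one | C=CC[C@@H]1O[C@@H]2C[C@H]1O[C@H](CC)[C@H](B3OC(C)(C)C(C)(C)O3)CC2=O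
F4 | step 6 | methyl (2R)-2-{[(2S,3R)-5-(benzenesulfonyl)-2-(prop-2-en-1-yl)oxolan-3-yl]oxy}butanoate (both anomers) | C=CC[C@@H]1OC(S(=O)(=O)c2ccccc2)C[C@H]1O[C@H](CC)C(=O)OC
F5 | step 14 | (1R,3R,4R,6R,7R,9S)-3-ethyl-9-(prop-2-en-1-yl)-6-[(triethylsilyl)oxy]-2,8-dioxabicyclo[5.2.1]decan-4-yl 4-nitrobenzoate | C=CC[C@@H]1O[C@@H]2C[C@H]1O[C@H](CC)[C@H](OC(=O)c3ccc(cc3)[N+](=O)[O-])C[C@H]2O[Si](CC)(CC)CC
F6 | step 14 | (1R,3R,4R,6R,7R,9S)-3-ethyl-9-(prop-2-en-1-yl)-6-[(triethylsilyl)oxy]-2,8-dioxabicyclo[5.2.1]decan-4-ol | C=CC[C@@H]1O[C@@H]2C[C@H]1O[C@H](CC)[C@H](O)C[C@H]2O[Si](CC)(CC)CC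
F7 | step 14 | triethyl{[(1R,3R,4S,6R,7R,9S)-4-bromo-3-ethyl-9-(prop-2-en-1-yl)-2,8-dioxabicyclo[5.2.1]decan-6-yl]oxy}silane | C=CC[C@@H]1O[C@@H]2C[C@H]1O[C@H](CC)[C@@H](Br)C[C@H]2O[Si](CC)(CC)CC
F8 | step 14 | (1R,3R,4S,6R,7R,9S)-4-bromo-3-ethyl-9-(prop-2-en-1-yl)-2,8-dioxabicyclo[5.2.1]decan-6-ol | C=CC[C@@H]1O[C@@H]2C[C@H]1O[C@H](CC)[C@@H](Br)C[C@H]2O
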